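**Retrosynthetic overview**

- The oxolane (O1, C2 aryl, C3 hydroxymethyl, C4 benzyl, C5) is closed last through its O1–C2 bond: the hydroxyl on C5 captures a benzylic cation at C2 in a 5-exo closure, which places the aryl group trans to C3.
- Enabling feature: C2 is the benzylic carbon of the 3,4,5-trimethoxyphenyl ring, and the 4-methoxy oxygen para to it stabilises the cation as a quinone-methide-like oxocarbenium ion. O1 on C5 is four atoms from C2, whereas the hydroxymethyl oxygen on C3 could only give an oxetane.
- O1, C5, C4, C3 and the hydroxymethyl carbon (at the acid oxidation level) are carried as a temporary γ-lactone ring. It directs the aldol addition that attaches C2 to the face trans to the C4 benzyl group (trans on the lactone is 3,4-cis on the oxolane), and its reduction frees O1–H and the CH2OH group. Aldol addition, reduction and ring switch are run in one flask.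
- The (S)-β-(3,4-dimethoxybenzyl)-γ-butyrolactone comes from (S)-epichlorohydrin and diethyl malonate through a cyclopropane-fused lactone, which an aryl copper reagent opens at its CH2; the ester is then removed.
- Ring order: cyclopropane and lactone (step 1, both temporary), cyclopropane opened (step 2), lactone opened and oxolane closed (step 4).

Key step: step 4

Remark on the chemistry: the carbinol carbon of the aldol adduct and of the triol (the future C2) is left undefined, because it passes through a planar cation. O1, C3, C4 and C5 keep their locants from the lactone to the oxolane.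

**Step 1**
Reactants: 1 diethyl malonate; 2 (S)-epichlorohydrin [(S)-2-(chloromethyl)oxirane]
Product: 5 ethyl (1R,5S)-2-oxo-3-oxabicyclo[3.1.0]hexane-1-carboxylate, via epoxy malonate 3 (not isolated), via cyclopropyl carbinol 4 (not isolated)
Conditions: NaOEt, EtOH, 0 °C → reflux
Reagents that add atoms: none
Why: Known malonate/epichlorohydrin cyclopropanation–lactonisation cascade: the malonate anion opens the oxirane at its CH2 and the alkoxide displaces chloride to give epoxide 3, the malonate carbanion opens 3 in a 3-exo-tet SN2 step with inversion at the stereocentre to 4, and the alkoxide of 4 lactonises onto the cis ester, so that C5 of 5 derives from the stereocentre of 2 and C1 is fixed by the cis ring fusion.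

**Step 2**
Reactants: 5 ethyl (1R,5S)-2-oxo-3-oxabicyclo[3.1.0]hexane-1-carboxylate; 6 4-bromo-1,2-dimethoxybenzene
Product: 8 ethyl (3R,4S)-4-(3,4-dimethoxybenzyl)-2-oxotetrahydrofuran-3-carboxylate, via Grignard reagent 7 (not isolated)
Conditions: Mg, THF, rt → 40 °C; then 5, CuI (10 mol %), THF, −30 → 0 °C; aq. NH4Cl
Reagents that add atoms: none
Why: Copper-catalysed homoconjugate addition of an aryl Grignard reagent to a doubly activated cyclopropane (known for this lactone class): the aryl copper species attacks the unsubstituted cyclopropane CH2, the bond to the carbon between the two carbonyl groups breaks to a stabilised enolate, and the C4 stereocentre, which is not involved, is retained (C3 epimerises freely; the trans isomer is drawn).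

**Step 3**
Reactants: 8 ethyl (3R,4S)-4-(3,4-dimethoxybenzyl)-2-oxotetrahydrofuran-3-carboxylate
Product: 9 (S)-4-(3,4-dimethoxybenzyl)dihydrofuran-2(3H)-one
Conditions: LiCl, DMSO–H2O, 140 °C
Reagents that add atoms: none
Why: Krapcho dealkoxycarbonylation: chloride dealkylates the ethyl ester of the malonate-type system, CO2 is lost and the lactone enolate is protonated, while the non-acidic C4 stereocentre is untouched.

**Step 4**
Reactants: 9 (S)-4-(3,4-dimethoxybenzyl)dihydrofuran-2(3H)-one; 10 3,4,5-trimethoxybenzaldehyde
Product: 13 [(2R,3S,4S)-4-(3,4-dimethoxybenzyl)-2-(3,4,5-trimethoxyphenyl)oxolan-3-yl]methanol (CNP0107562.1), via aldol adduct 11 (not isolated), via triol 12 (not isolated)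
Conditions: LiN(iPr)2 (LDA), THF, −78 °C; 10, −78 °C; LiAlH4, −78 → 0 °C; 3 M aq. HCl, THF, 0 °C → rt (to 40 °C if needed)
Reagents that add atoms: none
Why: Aldol addition, LiAlH4 reduction and SN1 cyclodehydration in one flask: the lithium enolate of 9 adds to 10 on the face anti to the C4 benzyl group, LiAlH4 added at −78 °C reduces the lactone of aldolate 11 before it can revert and turns the lactone ring oxygen into the free C5 hydroxyl of triol 12, and aqueous acid ionises the benzylic C2–OH to a cation that this hydroxyl captures. The closest known reaction type is the aldol, hydride reduction and acid cyclisation sequence by which 2-aryl-4-benzyl-3-(hydroxymethyl)oxolane lignans are made from β-benzyl-γ-butyrolactones, here telescoped. The oxolane closes by O1–C2 bond formation in a 5-exo mode onto the trigonal benzylic cation, which the para 4-methoxy oxygen of the trimethoxyphenyl ring stabilises. C3 is set by the lactone ring (trans to C4, which becomes 3,4-cis once the ring switches), C2 by product stability under reversible ionisation (aryl trans to the C3 hydroxymethyl group), and C4 is carried over from 9; the carbinol epimers of 11 and 12 converge. The step needs O- over C-capture of the cation and no loss of H3: the 5-exo hydroxyl capture should outrun Friedel–Crafts attack by the 3,4-dimethoxyphenyl ring and E1 elimination in dilute aqueous acid, and the hydroxymethyl oxygen on C3 could only form an oxetane.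

**Compound list**

1 | diethyl malonate | CCOC(=O)CC(=O)OCC | starting material
2 | (S)-epichlorohydrin, (S)-2-(chloromethyl)oxirane | ClC[C@@H]1CO1 | starting material
3 | diethyl (S)-2-(oxiran-2-ylmethyl)malonate | CCOC(=O)C(C[C@H]1CO1)C(=O)OCC | intermediate
4 | diethyl (S)-2-(hydroxymethyl)cyclopropane-1,1-dicarboxylate (sodium alkoxide in the flask) | CCOC(=O)C1(C[C@@H]1CO)C(=O)OCC | intermediate
5 | ethyl (1R,5S)-2-oxo-3-oxabicyclo[3.1.0]hexane-1-carboxylate | CCOC(=O)[C@@]12C[C@@H]1COC2=O | intermediate
6 | 4-bromo-1,2-dimethoxybenzene | COc1ccc(Br)cc1OC | starting material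
7 | (3,4-dimethoxyphenyl)magnesium bromide | COc1ccc([Mg]Br)cc1OC | intermediate
8 | ethyl (3R,4S)-4-(3,4-dimethoxybenzyl)-2-oxotetrahydrofuran-3-carboxylate (trans epimer drawn, C3 labile) | CCOC(=O)[C@@H]1C(=O)OC[C@H]1Cc2ccc(OC)c(OC)c2 | intermediate
9 | (S)-4-(3,4-dimethoxybenzyl)dihydrofuran-2(3H)-one | COc1ccc(C[C@@H]2COC(=O)C2)cc1OC | intermediate
10 | 3,4,5-trimethoxybenzaldehyde | COc1cc(C=O)cc(OC)c1OC | starting material
11 | (3R,4S)-4-(3,4-dimethoxybenzyl)-3-[hydroxy(3,4,5-trimethoxyphenyl)methyl]dihydrofuran-2(3H)-one (both carbinol epimers, lithium alkoxide in the flask) | COc1ccc(C[C@@H]2COC(=O)[C@H]2C(O)c3cc(OC)c(OC)c(OC)c3)cc1OC | intermediate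
12 | (2S,3S)-2-(3,4-dimethoxybenzyl)-3-[hydroxy(3,4,5-trimethoxyphenyl)methyl]butane-1,4-diol (both carbinol epimers) | COc1ccc(C[C@H](CO)[C@@H](CO)C(O)c2cc(OC)c(OC)c(OC)c2)cc1OC | intermediate
13 | [(2R,3S,4S)-4-(3,4-dimethoxybenzyl)-2-(3,4,5-trimethoxyphenyl)oxolan-3-yl]methanol | COc1ccc(C[C@@H]2CO[C@@H](c3cc(OC)c(OC)c(OC)c3)[C@@H]2CO)cc1OC | target

**Step count and risks**

Total step count: 4. Longest linear sequence: 4 steps (2 → 5 → 8 → 9 → 13).

Steps most likely to fail:

Step 4 (key step). What may go wrong: reversal of the aldol addition before the hydride has reduced the lactone; in the acid stage, capture of the C2 cation by the 3,4-dimethoxyphenyl ring instead of by oxygen, or epimerisation at C3 through elimination and re-protonation. The fallback sets out from 9 and comes back at 13; it works stepwise and replaces the acid-generated cation by a p-quinone methide formed under near-neutral conditions. Syringaldehyde is silylated (TBSCl, imidazole, DMF) to 4-[(tert-butyldimethylsilyl)oxy]-3,5-dimethoxybenzaldehyde F1. The lithium enolate of 9 is added to it at −78 °C and the mixture is quenched cold with AcOH, so that the silylated aldol adduct F2 is isolated. LiAlH4 in THF at 0 °C should give the silylated triol F3. Bu4NF in THF buffered with AcOH removes the silyl group; the free p-hydroxybenzylic alcohol should lose water to the p-quinone methide, to which the C5 hydroxyl adds in a 5-exo oxa-1,6-addition to give 4-[(2R,3S,4S)-4-(3,4-dimethoxybenzyl)-3-(hydroxymethyl)oxolan-2-yl]-2,6-dimethoxyphenol F4. MeI, K2CO3 in acetone methylates the phenol only and gives 13.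

Step 2. What may go wrong: addition of the Grignard reagent to the lactone or ester carbonyl instead of copper-mediated opening of the cyclopropane, and homocoupling of the aryl reagent. The fallback sets out from 5 and comes back at 8 without an organomagnesium reagent. MgI2 in THF opens the activated cyclopropane at its CH2 to ethyl (4S)-4-(iodomethyl)-2-oxotetrahydrofuran-3-carboxylate F5. A nickel-catalysed reductive cross-electrophile coupling of this primary iodide with 6 (NiI2, 4,4'-di-tert-butyl-2,2'-bipyridine, Zn, DMA, 60 °C) should then give 8.

Step 1. What may go wrong: partial loss of enantiomeric purity, because direct displacement of chloride by the malonate anion competes with epoxide opening and leads into the enantiomeric series. The fallback sets out from 1 and comes back at 5. Compound 2 is replaced by (R)-glycidyl 3-nitrobenzenesulfonate (NaH, THF), whose sulfonate is displaced first, so that the same epoxy malonate 3 is reached by a single pathway; NaOEt in EtOH then closes the cyclopropane (4) and the lactone (5). No compound outside the list is made (F0).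

**Further compounds**

F1 | step 4 | 4-[(tert-butyldimethylsilyl)oxy]-3,5-dimethoxybenzaldehyde | CC(C)(C)[Si](C)(C)Oc1c(OC)cc(C=O)cc1OC
F2 | step 4 | (3R,4S)-3-{[4-(tert-butyldimethylsilyloxy)-3,5-dimethoxyphenyl](hydroxy)methyl}-4-(3,4-dimethoxybenzyl)dihydrofuran-2(3H)-one | COc1ccc(C[C@@H]2COC(=O)[C@H]2C(O)c3cc(OC)c(O[Si](C)(C)C(C)(C)C)c(OC)c3)cc1OC
F3 | step 4 | (2S,3S)-2-(3,4-dimethoxybenzyl)-3-{[4-(tert-butyldimethylsilyloxy)-3,5-dimethoxyphenyl](hydroxy)methyl}butane-1,4-diol | COc1ccc(C[C@H](CO)[C@@H](CO)C(O)c2cc(OC)c(O[Si](C)(C)C(C)(C)C)c(OC)c2)cc1OC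
F4 | step 4 | 4-[(2R,3S,4S)-4-(3,4-dimethoxybenzyl)-3-(hydroxymethyl)oxolan-2-yl]-2,6-dimethoxyphenol | COc1ccc(C[C@@H]2CO[C@@H](c3cc(OC)c(O)c(OC)c3)[C@@H]2CO)cc1OC
F5 | step 2 | ethyl (4S)-4-(iodomethyl)-2-oxotetrahydrofuran-3-carboxylate | CCOC(=O)C1C(=O)OC[C@H]1CI
F0 | step 1 | none | none
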